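The data were computed with made-up constants, and the scatter is random.

The count of starting complex is conserved: side product, starting complex, complex with three exchanged and an unseen remainder always sum to the charge. In teal at 1.04 d that remainder is 29.0% beside 32% of starting complex, a near-even split.

| setting | teal | blue | violet | red | maple | larch | birch |
|---|---|---|---|---|---|---|---|
| starting complex | 0.25 M | 0.12 M | 0.50 M | 0.25 M | 0.25 M | 0.25 M (fed, over 50 h) | 0.25 M |
| incoming ligand | 0.263 M | 0.263 M | 0.263 M | 0.263 M | 0.263 M (fed, over 50 h) | 0.263 M | 0.263 M |
| leaving ligand | 1.25 M | 1.25 M | 1.25 M | 0.62 M | 1.25 M | 1.25 M | 1.25 M |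
| remark | run made earlier | run made earlier | run made earlier | run made earlier | all else is in the flask from the start; the feed brings no volume worth counting | all else is in the flask from the start; the feed brings no volume worth counting | everything together at the start |
| time |  |  |  |  | 2.5 d | 2.5 d | 2.5 d |

| run | time / d | side product / % | complex with three exchanged / % | starting complex / % |
|---|---|---|---|---|
| teal | 0.208 | 13 | 5 | 46 |
| teal | 0.333 | 17 | 4 | 41 |
| teal | 0.500 | 21 | 4 | 38 |
| teal | 0.625 | 25 | 5 | 37 |
| teal | 1.04 | 36 | 3 | 32 |
| teal | 1.67 | 47 | 5 | 23 |
| teal | 2.50 | 57 | 4 | 21 |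
| blue | 0.250 | 6 | 17 | 33 |
| blue | 0.333 | 3 | 16 | 29 |
| blue | 0.500 | 9 | 16 | 32 |
| blue | 0.833 | 12 | 19 | 29 |
| blue | 1.25 | 18 | 19 | 27 |
| blue | 2.08 | 28 | 14 | 22 |
| blue | 3.00 | 35 | 13 | 21 |
| violet | 0.250 | 22 | 0 | 52 |
| violet | 0.333 | 27 | 3 | 47 |
| violet | 0.500 | 39 | 3 | 44 |
| violet | 0.833 | 51 | 0 | 38 |
| violet | 1.25 | 56 | 2 | 28 |
| violet | 2.08 | 70 | 0 | 21 |
| violet | 3.00 | 76 | 1 | 16 |
| red | 0.625 | 26 | 9 | 32 |
| red | 1.25 | 36 | 7 | 24 |
| red | 1.67 | 44 | 10 | 22 |
| red | 2.50 | 52 | 10 | 16 |
| red | 3.00 | 54 | 9 | 18 |

(standard deviation of a reading: 2 percentage points)

- a species is counted by the starting complex in it: one side product counts as two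
- the earlier runs were read with a standard deviation of 2 percentage points

- which flask leads in amount of side product, in percent of the starting complex charged ("all alike" within 1.5 percentage points) (maple / larch / birch / all alike)
- how much side product is there at the end, in percent of the starting complex charged: maple
- how much side product is there at the end, in percent of the starting complex charged: larch
- how much side product is there at the end, in percent of the starting complex charged: birch

Exchange is fast: teal's starting complex has dropped to 46% by 0.208 d. With an even split, side product grows as the square of the unpaired fraction, and its fraction is time over time plus a pairing half-time, the second-order half-life of the charge. That half-time is time multiplied by unpaired over paired fraction, and teal at 1.04 d reads 1.85 d. It should scale inversely with the charge, so violet should show 76.4% at 3.00 d, and it reads 76%. Blue, however, reads 5.57 d where scaling gives 3.85 d.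

My own reckoning takes two extremes. With everything present from the start, as in birch, side product reaches 57.5%. With the fed species arriving in one lump when the feed ends, the clock runs only from then, giving 18.4%. Maple and larch lie between. At half of the feed time, larch holds half its charge, so its rate is a quarter of the full-charge rate. Maple has by then received ligand for half of its complex, close to the even split, so my reckoning puts maple near the top. A rate growing as the square of the time during the feed gives larch 1.11 d of full-charge clock and so 37.5%, midway between the extremes. The forecast gives 52% for maple, 33% for larch and 57% for birch, with birch leading and, of larch, “The rate builds only late”.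

The flasks give 53.7% for maple, 35.1% for larch and 57.1% for birch, so birch leads.

    starting complex + incoming ligand ⇌ leaving ligand + complex with one exchanged (K = 11.0, k = 9.90 × 10⁻⁴ M⁻¹ s⁻¹)
    complex with one exchanged + incoming ligand ⇌ leaving ligand + complex with two exchanged (K = 4.80, k = 0.00150 M⁻¹ s⁻¹)
    complex with two exchanged + incoming ligand ⇌ leaving ligand + complex with three exchanged (K = 13.0, k = 0.00120 M⁻¹ s⁻¹)
    starting complex + complex with one exchanged → side product (k = 7.80 × 10⁻⁵ M⁻¹ s⁻¹)

Read through the pairing half-time, maple has worked 2.15 d of full-charge clock and larch 1.001 d. Birch's result moves by 5 points at a charge of 0.217 M or 0.291 M. A neighbouring flask, charged with 0.62 M of starting complex and so holding 0.424 equiv of incoming ligand, has a scaled half-time of 0.746 d, which gives 77.0%. That neighbouring flask reaches 73.0% of side product, with 24.0% of starting complex remaining.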